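**Retrosynthetic overview**
1. The strategy rests on the six-membered ring: C1 ketone, C2=C3 with the amide nitrogen on C2, quaternary carbinol C4, and the C5–C6 oxirane anti to the C4 hydroxyl. The C1–C2–C3 arm is an epoxy-ketone arm that nitrogen has opened and that has then lost its C3 oxygen. The ring therefore maps onto a mirror-symmetric 2,3:5,6-diepoxy-4-oxycyclohexanone, with the mirror plane through C1 and C4.
2. Disconnections, with the triene numbered C7 to C13 outward from C4: the C8–C9 bond by Stille coupling (core E-vinylstannane plus a bromodienamide carrying the five-membered ring); the N-acyl bond at C2 ((R,E)-2,4-dimethyloct-2-enoyl chloride); and C2–N with C2=C3, taken back to the meso diepoxide by catalytic azidolysis that selects one enantiotopic oxirane, followed by β-elimination.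
3. Ring order: the carbocycle is the benzene ring of 4-[(trimethylsilyl)ethynyl]phenol after dearomatisation. Both oxiranes are closed together by a double nucleophilic epoxidation, and one is opened again in the key step. The five-membered ring is bought as cyclopentane-1,3-dione and arrives in the last step.
4. Stereocontrol: C4/C5/C6 relative configuration comes from epoxidation on the alkyne face, and their absolute configuration from the catalyst. The chain methyl centre comes from an Evans methylation. Alkene geometry comes from a stabilised Wittig reaction, a syn hydrostannylation and an all-trans C5 building block.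

Key step: step 4

Assumption: the sense of induction of (salen)CrN3 on this substrate class cannot be derived from known cases, so the ligand enantiomer that leads to 7 is assigned from the first run, both being equally available; glutaconaldehyde potassium salt is taken as a catalogue compound.

The ring numbering of overview line 1 is used in all names.

Step 1
Reactants: 1 4-[(trimethylsilyl)ethynyl]phenol
Product: 2 4-hydroxy-4-[(trimethylsilyl)ethynyl]cyclohexa-2,5-dien-1-one
Conditions: PhI(OAc)2 (1.1 equiv), MeCN/H2O (3:1), 0 °C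
Reagents that add atoms: water, O
Why: Oxidative dearomatisation of a para-substituted phenol by a hypervalent iodine diacetate, in which the phenol-bound iodane leaves as PhI while water is captured at the alkynyl-bearing para carbon to give the achiral para-quinol, the C-silyl cap keeping the alkyne out of the reaction.

Step 2
Reactants: 2 4-hydroxy-4-[(trimethylsilyl)ethynyl]cyclohexa-2,5-dien-1-one
Product: 3 4-(triethylsilyloxy)-4-[(trimethylsilyl)ethynyl]cyclohexa-2,5-dien-1-one
Conditions: Et3SiOTf, 2,6-lutidine, CH2Cl2, −78 → 0 °C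
Reagents that add atoms: triethylsilyl trifluoromethanesulfonate, CC[Si](CC)(CC)OS(=O)(=O)C(F)(F)F
Why: Silyl triflate silylation of a hindered tertiary carbinol with a non-nucleophilic base, chosen so that the C4 oxygen can no longer guide a peroxide by hydrogen bonding and instead screens its own ring face.

Step 3
Reactants: 3 4-(triethylsilyloxy)-4-[(trimethylsilyl)ethynyl]cyclohexa-2,5-dien-1-one
Product: 5 meso-(2R,3S,5R,6S)-2,3:5,6-diepoxy-4-(triethylsilyloxy)-4-[(trimethylsilyl)ethynyl]cyclohexan-1-one (both oxiranes on the alkyne face and trans to OSiEt3), via racemic monoepoxy enone 4 (not isolated)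
Conditions: t-BuOOH (anhydrous, in decane, 3 equiv), DBU, CH2Cl2, 0 °C → rt
Reagents that add atoms: tert-butyl hydroperoxide, CC(C)(C)OO
Why: Weitz–Scheffer nucleophilic epoxidation run twice, in which t-BuOO− adds to C5 and then to C3 from the ring face that carries the rod-like alkyne, away from the OSiEt3 group, and each peroxy enolate closes its oxirane on that same face, so C2, C3, C5 and C6 are set by substrate control and the meso cis-diepoxide should result.

Step 4
Reactants: 5 meso-(2R,3S,5R,6S)-2,3:5,6-diepoxy-4-(triethylsilyloxy)-4-[(trimethylsilyl)ethynyl]cyclohexan-1-one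
Product: 7 (4S,5R,6S)-2-azido-5,6-epoxy-4-(triethylsilyloxy)-4-[(trimethylsilyl)ethynyl]cyclohex-2-en-1-one, via trans azido silyl ether 6 (not isolated)
Conditions: TMSN3 (1.05 equiv), (salen)CrN3 (5 mol %, of the handedness that delivers 7; salen = N,N'-bis(3,5-di-tert-butylsalicylidene)-trans-1,2-cyclohexanediaminate), t-BuOMe, −10 °C → rt; then DBU (1.1 equiv), 0 °C, same flask
Reagents that add atoms: azidotrimethylsilane, C[Si](C)(C)N=[N+]=[N-]
Why: Proposed new method: one (salen)Cr centre of trivalent chromium binds an oxirane oxygen as a Lewis acid while a second (salen)CrN3 unit delivers azide to the adjacent carbonyl-flanked carbon C2 with SN2 inversion, TMSN3 silylates the C3 alkoxide and regenerates the chromium azide to give trans azido silyl ether 6, and DBU then removes the doubly activated C2 proton so that the C3 siloxide leaves by E1cB and C2=C3 forms. The closest known reaction types are the (salen)CrN3-catalysed desymmetrising azidolysis of simple meso epoxides with TMSN3 and the conversion of α,β-epoxy ketones into 2-azido enones by azide opening and dehydration, neither of which has been shown on a meso bis(epoxy) ketone or with a choice between two enantiotopic epoxy-ketone arms. No ring is closed: one oxirane is spent on the C2–N bond and the C2=C3 bond, and the other survives as the C5–C6 epoxide. The C2 and C3 centres of 6 are erased by the elimination, so the only lasting stereochemical event is the ligand-controlled choice of the oxirane whose α-carbon is R-configured, which fixes C4, C5 and C6 together as 4S,5R,6S (the same spatial arrangement as 4R,5R,6S in the target, where only the priority order at C4 differs). Attack at C2 rather than C3 is secured by carbonyl acceleration of substitution at the α-carbon and by the neopentyl-like shielding of C3 by quaternary C4, the silyl cap on the C3 oxygen blocks retro-aldol ring cleavage, and the near-stoichiometric charge of TMSN3 protects the second oxirane. Any over-reaction should remove mainly the minor enantiomer, because that one still holds the oxirane the catalyst prefers.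

Step 5
Reactants: 8 hexanoyl chloride; 9 (R)-4-benzyl-2-oxazolidinone
Product: 10 (R)-4-benzyl-3-hexanoyloxazolidin-2-one
Conditions: Et3N, DMAP (cat.), CH2Cl2, 0 °C → rt
Reagents that add atoms: none
Why: DMAP-catalysed N-acylation of the oxazolidinone by the acid chloride, a standard way of loading an Evans auxiliary without strong base.

Step 6
Reactants: 10 (R)-4-benzyl-3-hexanoyloxazolidin-2-one
Product: 12 (R)-4-benzyl-3-[(R)-2-methylhexanoyl]oxazolidin-2-one, via sodium Z-enolate 11 (not isolated)
Conditions: NaHMDS, THF, −78 °C; then MeI, −78 → −40 °C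
Reagents that add atoms: iodomethane, CI
Why: Evans asymmetric alkylation, in which the chelated Z-enolate 11 is methylated on the face opposite the benzyl group of the (R)-auxiliary, which sets the R configuration at the new methyl-bearing carbon.

Step 7
Reactants: 12 (R)-4-benzyl-3-[(R)-2-methylhexanoyl]oxazolidin-2-one
Product: 13 (R)-2-methylhexan-1-ol
Conditions: LiBH4, H2O (1 equiv), Et2O, 0 °C
Reagents that add atoms: none
Why: Reductive removal of the auxiliary, in which borohydride attacks the exocyclic imide carbonyl and takes it to the primary alcohol without enolisation, so the R centre is kept.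

Step 8
Reactants: 13 (R)-2-methylhexan-1-ol
Product: 14 (R)-2-methylhexanal
Conditions: TEMPO (10 mol %), PhI(OAc)2, CH2Cl2, rt
Reagents that add atoms: none
Why: Oxoammonium (TEMPO) oxidation with PhI(OAc)2 as terminal oxidant stops at the aldehyde under nearly neutral conditions, so the α-stereocentre should not epimerise.

Step 9
Reactants: 14 (R)-2-methylhexanal; 15 ethyl 2-(triphenylphosphoranylidene)propanoate
Product: 16 ethyl (R,E)-2,4-dimethyloct-2-enoate
Conditions: CH2Cl2, rt → 40 °C
Reagents that add atoms: none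
Why: Wittig olefination with a stabilised α-methyl ylide, which places the ester trans to the branched alkyl group and gives the E trisubstituted alkene without touching the allylic centre.

Step 10
Reactants: 16 ethyl (R,E)-2,4-dimethyloct-2-enoate
Product: 17 (R,E)-2,4-dimethyloct-2-enoic acid
Conditions: LiOH, THF/MeOH/H2O, 40 °C; then 1 M HCl
Reagents that add atoms: lithium hydroxide, [Li+].[OH-]
Why: Saponification by acyl addition–elimination of hydroxide, under which the γ-hydrogen at the stereocentre is not acidic enough to be exchanged.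

Step 11
Reactants: 17 (R,E)-2,4-dimethyloct-2-enoic acid
Product: 18 (R,E)-2,4-dimethyloct-2-enoyl chloride
Conditions: (COCl)2, DMF (cat.), CH2Cl2, 0 °C → rt; concentrate, use crude
Reagents that add atoms: oxalyl chloride, O=C(Cl)C(=O)Cl
Why: Acid chloride formation under Vilsmeier-type DMF catalysis at or below room temperature, with no base present that could deconjugate the enoyl system.

Step 12
Reactants: 7 (4S,5R,6S)-2-azido-5,6-epoxy-4-(triethylsilyloxy)-4-[(trimethylsilyl)ethynyl]cyclohex-2-en-1-one
Product: 20 (4S,5R,6S)-2-amino-5,6-epoxy-4-(triethylsilyloxy)-4-[(trimethylsilyl)ethynyl]cyclohex-2-en-1-one, via iminophosphorane 19 (not isolated)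
Conditions: PPh3, THF/H2O (10:1), 0 °C → rt, dark; used at once
Reagents that add atoms: none
Why: Staudinger reduction, in which PPh3 attacks the terminal azide nitrogen, dinitrogen is lost and water hydrolyses iminophosphorane 19 to the primary 2-amino enone under neutral conditions that leave the oxirane, alkyne and silyl ether alone.

Step 13
Reactants: 20 (4S,5R,6S)-2-amino-5,6-epoxy-4-(triethylsilyloxy)-4-[(trimethylsilyl)ethynyl]cyclohex-2-en-1-one; 18 (R,E)-2,4-dimethyloct-2-enoyl chloride
Product: 21 (R,E)-N-{(4S,5R,6S)-5,6-epoxy-1-oxo-4-(triethylsilyloxy)-4-[(trimethylsilyl)ethynyl]cyclohex-2-en-2-yl}-2,4-dimethyloct-2-enamide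
Conditions: pyridine, CH2Cl2, 0 °C → rt
Reagents that add atoms: none
Why: N-acylation of the enamine nitrogen through the acylpyridinium ion, pyridine being too weak a base to remove the γ-hydrogen of 18 and form a vinylketene, which would erase the R centre.

Step 14
Reactants: 21 (R,E)-N-{(4S,5R,6S)-5,6-epoxy-1-oxo-4-(triethylsilyloxy)-4-[(trimethylsilyl)ethynyl]cyclohex-2-en-2-yl}-2,4-dimethyloct-2-enamide
Product: 23 (R,E)-N-[(4S,5R,6S)-5,6-epoxy-4-ethynyl-4-hydroxy-1-oxocyclohex-2-en-2-yl]-2,4-dimethyloct-2-enamide, via terminal alkyne triethylsilyl ether 22 (not isolated)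
Conditions: Bu4NF/AcOH (1:1, 3 equiv), THF, 0 °C → rt
Reagents that add atoms: none
Why: Fluoride-induced cleavage of the alkynyl C–Si bond and then of the O–Si bond, with acetic acid keeping the C4 oxygen protonated so that a Payne rearrangement of the anti epoxy alcohol and base damage to the epoxy ketone are avoided.

Step 15
Reactants: 23 (R,E)-N-[(4S,5R,6S)-5,6-epoxy-4-ethynyl-4-hydroxy-1-oxocyclohex-2-en-2-yl]-2,4-dimethyloct-2-enamide
Product: 24 (R,E)-N-{(4S,5R,6S)-5,6-epoxy-4-hydroxy-1-oxo-4-[(E)-2-(tributylstannyl)vinyl]cyclohex-2-en-2-yl}-2,4-dimethyloct-2-enamide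
Conditions: Bu3SnH (slow addition), PdCl2(PPh3)2 (3 mol %), THF, 0 °C
Reagents that add atoms: tributyltin hydride, CCCC[SnH](CCCC)CCCC
Why: Palladium-catalysed hydrostannylation, in which Bu3SnH reduces the divalent palladium precatalyst to zerovalent palladium, H and Sn add syn across the terminal alkyne and quaternary C4 steers tin to the terminal carbon, giving the E-vinylstannane faster than the hindered amido enone can be reduced.

Step 16
Reactants: 25 glutaconaldehyde potassium salt (potassium (1E,3E)-5-oxopenta-1,3-dien-1-olate)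
Product: 26 (2E,4E)-5-bromopenta-2,4-dienal
Conditions: Ph3PBr2, CH2Cl2, 0 °C → rt; then p-TsOH (cat.), rt
Reagents that add atoms: dibromotriphenylphosphorane, BrP(Br)(c1ccccc1)(c1ccccc1)c1ccccc1
Why: Oxygen-to-bromine exchange on a vinylogous formate enolate by O-phosphonium activation and addition–elimination of bromide, after which acid-catalysed equilibration converges on the all-trans bromodienal.

Step 17
Reactants: 26 (2E,4E)-5-bromopenta-2,4-dienal
Product: 27 (2E,4E)-5-bromopenta-2,4-dienoic acid
Conditions: NaClO2, NaH2PO4, 2-methylbut-2-ene, t-BuOH/H2O, rt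
Reagents that add atoms: sodium chlorite, [Na+].[O-]Cl=O
Why: Pinnick oxidation, in which chlorous acid adds to the aldehyde and fragments to the carboxylic acid while the alkene scavenger takes up the hypochlorous acid, so the bromodiene keeps its geometry.

Step 18
Reactants: 28 cyclopentane-1,3-dione
Product: 29 2-(2-phenylhydrazinylidene)cyclopentane-1,3-dione
Conditions: PhN2BF4, NaOAc, EtOH/H2O, 0 °C
Reagents that add atoms: benzenediazonium tetrafluoroborate, N#[N+]c1ccccc1.F[B-](F)(F)F
Why: Azo coupling of the enolised 1,3-dione at its nucleophilic C2 with an arenediazonium salt, the product resting as the hydrogen-bonded hydrazone tautomer.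

Step 19
Reactants: 29 2-(2-phenylhydrazinylidene)cyclopentane-1,3-dione
Product: 30 2-amino-3-hydroxycyclopent-2-en-1-one hydrochloride
Conditions: H2 (1 atm), 10% Pd/C, HCl, MeOH, rt
Reagents that add atoms: hydrogen chloride, Cl
Why: Catalytic hydrogenation of the C=N bond and hydrogenolysis of the N–N bond leave the C2 nitrogen as a primary amine, which is held as its hydrochloride to prevent self-condensation and air oxidation.

Step 20
Reactants: 27 (2E,4E)-5-bromopenta-2,4-dienoic acid
Product: 31 (2E,4E)-5-bromopenta-2,4-dienoyl chloride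
Conditions: (COCl)2, DMF (cat.), CH2Cl2, 0 °C → rt; concentrate, use crude
Reagents that add atoms: oxalyl chloride, O=C(Cl)C(=O)Cl
Why: Acid chloride formation under Vilsmeier-type DMF catalysis, mild enough to keep both double bonds trans.

Step 21
Reactants: 31 (2E,4E)-5-bromopenta-2,4-dienoyl chloride; 30 2-amino-3-hydroxycyclopent-2-en-1-one hydrochloride
Product: 32 (2E,4E)-5-bromo-N-(2-hydroxy-5-oxocyclopent-1-en-1-yl)penta-2,4-dienamide
Conditions: Et3N (2.2 equiv), CH2Cl2/DMF, −10 °C → rt
Reagents that add atoms: none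
Why: N-acylation of the liberated amino enol by the acid chloride, any enol ester formed first passing its acyl group to nitrogen by O-to-N transfer because the hydrogen-bonded amide is the more stable isomer.

Step 22
Reactants: 24 (R,E)-N-{(4S,5R,6S)-5,6-epoxy-4-hydroxy-1-oxo-4-[(E)-2-(tributylstannyl)vinyl]cyclohex-2-en-2-yl}-2,4-dimethyloct-2-enamide; 32 (2E,4E)-5-bromo-N-(2-hydroxy-5-oxocyclopent-1-en-1-yl)penta-2,4-dienamide
Product: 33 target CNP0259711.3, (2E,4E,6E)-7-[(4R,5R,6S)-2-{[(R,E)-2,4-dimethyloct-2-enoyl]amino}-5,6-epoxy-4-hydroxy-1-oxocyclohex-2-en-4-yl]-N-(2-hydroxy-5-oxocyclopent-1-en-1-yl)hepta-2,4,6-trienamide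
Conditions: PdCl2(MeCN)2 (5 mol %), DMF, rt, argon, dark
Reagents that add atoms: none
Why: Stille coupling, in which the stannane reduces the divalent palladium precatalyst to ligand-poor zerovalent palladium and oxidative addition into C–Br, transmetallation and reductive elimination all proceed with retention, forming C8–C9 and the all-E triene under neutral conditions that spare the oxirane, the tertiary carbinol, the enol and both amides.

**Compound list**
1 | 4-[(trimethylsilyl)ethynyl]phenol | C[Si](C)(C)C#Cc1ccc(O)cc1 | starting material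
2 | 4-hydroxy-4-[(trimethylsilyl)ethynyl]cyclohexa-2,5-dien-1-one | O=C1C=CC(O)(C#C[Si](C)(C)C)C=C1 | intermediate
3 | 4-(triethylsilyloxy)-4-[(trimethylsilyl)ethynyl]cyclohexa-2,5-dien-1-one | O=C1C=CC(C#C[Si](C)(C)C)(O[Si](CC)(CC)CC)C=C1 | intermediate
4 | racemic (4S*,5R*,6S*)-5,6-epoxy-4-(triethylsilyloxy)-4-[(trimethylsilyl)ethynyl]cyclohex-2-en-1-one, oxirane trans to OSiEt3, one enantiomer drawn, not isolated | O=C1C=C[C@](O[Si](CC)(CC)CC)(C#C[Si](C)(C)C)[C@@H]2O[C@H]12 | intermediate
5 | meso-(2R,3S,5R,6S)-2,3:5,6-diepoxy-4-(triethylsilyloxy)-4-[(trimethylsilyl)ethynyl]cyclohexan-1-one, both oxiranes trans to OSiEt3 | O=C1[C@@H]2O[C@@H]2[C@](O[Si](CC)(CC)CC)(C#C[Si](C)(C)C)[C@@H]3O[C@H]13 | intermediate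
6 | (2S,3S,4S,5R,6S)-2-azido-5,6-epoxy-4-(triethylsilyloxy)-3-(trimethylsilyloxy)-4-[(trimethylsilyl)ethynyl]cyclohexan-1-one, azide trans to C3–OSiMe3, not isolated | [N-]=[N+]=N[C@H]1[C@H](O[Si](C)(C)C)[C@](O[Si](CC)(CC)CC)(C#C[Si](C)(C)C)[C@@H]2O[C@@H]2C1=O | intermediate
7 | (4S,5R,6S)-2-azido-5,6-epoxy-4-(triethylsilyloxy)-4-[(trimethylsilyl)ethynyl]cyclohex-2-en-1-one | [N-]=[N+]=NC1=C[C@](O[Si](CC)(CC)CC)(C#C[Si](C)(C)C)[C@@H]2O[C@@H]2C1=O | intermediate
8 | hexanoyl chloride | CCCCCC(Cl)=O | starting material
9 | (R)-4-benzyl-2-oxazolidinone | O=C1N[C@H](Cc2ccccc2)CO1 | starting material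
10 | (R)-4-benzyl-3-hexanoyloxazolidin-2-one | CCCCCC(=O)N1[C@H](Cc2ccccc2)COC1=O | intermediate
11 | sodium Z-enolate of 10, not isolated | [Na+].CCCC/C=C(\[O-])N1[C@H](Cc2ccccc2)COC1=O | intermediate
12 | (R)-4-benzyl-3-[(R)-2-methylhexanoyl]oxazolidin-2-one | CCCC[C@@H](C)C(=O)N1[C@H](Cc2ccccc2)COC1=O | intermediate
13 | (R)-2-methylhexan-1-ol | CCCC[C@@H](C)CO | intermediate
14 | (R)-2-methylhexanal | CCCC[C@@H](C)C=O | intermediate
15 | ethyl 2-(triphenylphosphoranylidene)propanoate | CCOC(=O)C(C)=P(c1ccccc1)(c1ccccc1)c1ccccc1 | starting material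
16 | ethyl (R,E)-2,4-dimethyloct-2-enoate | CCCC[C@@H](C)/C=C(\C)C(=O)OCC | intermediate
17 | (R,E)-2,4-dimethyloct-2-enoic acid | CCCC[C@@H](C)/C=C(\C)C(=O)O | intermediate
18 | (R,E)-2,4-dimethyloct-2-enoyl chloride | CCCC[C@@H](C)/C=C(\C)C(=O)Cl | intermediate
19 | (4S,5R,6S)-5,6-epoxy-4-(triethylsilyloxy)-4-[(trimethylsilyl)ethynyl]-2-[(triphenylphosphoranylidene)amino]cyclohex-2-en-1-one, not isolated | c1ccccc1P(c1ccccc1)(c1ccccc1)=NC1=C[C@](O[Si](CC)(CC)CC)(C#C[Si](C)(C)C)[C@@H]2O[C@@H]2C1=O | intermediate
20 | (4S,5R,6S)-2-amino-5,6-epoxy-4-(triethylsilyloxy)-4-[(trimethylsilyl)ethynyl]cyclohex-2-en-1-one | NC1=C[C@](O[Si](CC)(CC)CC)(C#C[Si](C)(C)C)[C@@H]2O[C@@H]2C1=O | intermediate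
21 | (R,E)-N-{(4S,5R,6S)-5,6-epoxy-1-oxo-4-(triethylsilyloxy)-4-[(trimethylsilyl)ethynyl]cyclohex-2-en-2-yl}-2,4-dimethyloct-2-enamide | CCCC[C@@H](C)/C=C(\C)C(=O)NC1=C[C@](O[Si](CC)(CC)CC)(C#C[Si](C)(C)C)[C@@H]2O[C@@H]2C1=O | intermediate
22 | (R,E)-N-[(4S,5R,6S)-5,6-epoxy-4-ethynyl-1-oxo-4-(triethylsilyloxy)cyclohex-2-en-2-yl]-2,4-dimethyloct-2-enamide, not isolated | CCCC[C@@H](C)/C=C(\C)C(=O)NC1=C[C@](O[Si](CC)(CC)CC)(C#C)[C@@H]2O[C@@H]2C1=O | intermediate
23 | (R,E)-N-[(4S,5R,6S)-5,6-epoxy-4-ethynyl-4-hydroxy-1-oxocyclohex-2-en-2-yl]-2,4-dimethyloct-2-enamide | CCCC[C@@H](C)/C=C(\C)C(=O)NC1=C[C@](O)(C#C)[C@@H]2O[C@@H]2C1=O | intermediate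
24 | (R,E)-N-{(4S,5R,6S)-5,6-epoxy-4-hydroxy-1-oxo-4-[(E)-2-(tributylstannyl)vinyl]cyclohex-2-en-2-yl}-2,4-dimethyloct-2-enamide | CCCC[C@@H](C)/C=C(\C)C(=O)NC1=C[C@](O)(/C=C/[Sn](CCCC)(CCCC)CCCC)[C@@H]2O[C@@H]2C1=O | intermediate
25 | glutaconaldehyde potassium salt | [K+].[O-]/C=C/C=C/C=O | starting material
26 | (2E,4E)-5-bromopenta-2,4-dienal | O=C/C=C/C=C/Br | intermediate
27 | (2E,4E)-5-bromopenta-2,4-dienoic acid | OC(=O)/C=C/C=C/Br | intermediate
28 | cyclopentane-1,3-dione | O=C1CCC(=O)C1 | starting material
29 | 2-(2-phenylhydrazinylidene)cyclopentane-1,3-dione | O=C1CCC(=O)C1=NNc1ccccc1 | intermediate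
30 | 2-amino-3-hydroxycyclopent-2-en-1-one hydrochloride | Cl.NC1=C(O)CCC1=O | intermediate
31 | (2E,4E)-5-bromopenta-2,4-dienoyl chloride | ClC(=O)/C=C/C=C/Br | intermediate
32 | (2E,4E)-5-bromo-N-(2-hydroxy-5-oxocyclopent-1-en-1-yl)penta-2,4-dienamide | O=C(/C=C/C=C/Br)NC1=C(O)CCC1=O | intermediate
33 | CNP0259711.3 | CCCC[C@@H](C)/C=C(\C)C(=O)NC1=C[C@](O)(/C=C/C=C/C=C/C(=O)NC2=C(O)CCC2=O)[C@@H]2O[C@@H]2C1=O | target

**Step count**
Total: 22 steps. Longest linear sequence: 11 steps (8 → 10 → 12 → 13 → 14 → 16 → 17 → 18 → 21 → 23 → 24 → 33, that is steps 5–11, 13, 14, 15 and 22). The core branch from 1 runs over 9 steps.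

**Steps most likely to fail**

1. Step 4.
   - What may go wrong: weak discrimination between the two enantiotopic oxiranes, azide attack at C3 instead of C2, loss of dinitrogen from the azido enolate before the siloxide leaves, or opening of the second oxirane.
   - Fallback: known chemistry, with resolution in place of desymmetrisation.
   - Setting out from 5, NaN3/AcOH in aqueous DMF should open one oxirane at its α-carbon with no preference between the arms. This gives the racemic trans-2-azido-3-hydroxy ketone F1.
   - MsCl/Et3N converts it into the racemic C3 mesylate F2, which eliminates in the same flask. The product is the racemic azido enone, that is 7 together with the mirror-image azido enone F3.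
   - PPh3 in wet THF, as in step 12, carries the pair through 19 and the mirror-image iminophosphorane F4 to 20 and the mirror-image amine F5.
   - Acylation with enantiopure 18, as in step 13, gives 21 and the diastereomeric amide F6. These are separated by preparative HPLC, and the route is rejoined at 21.

2. Step 3.
   - What may go wrong: poor facial selectivity in either peroxide addition (entry on the OSiEt3 face, or a second oxirane trans to the first), or base-induced loss of the alkynyl silyl group.
   - Fallback: hydroxyl-directed electrophilic epoxidation in place of sterically steered nucleophilic epoxidation.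
   - Setting out from 3, Luche reduction (NaBH4, CeCl3·7H2O, MeOH, −78 °C) should deliver hydride to C1 from the face of the C4 oxygen. This gives the trans-1,4-dioxygenated dienol F7, with its C1 hydroxyl on the alkyne face.
   - m-CPBA in Na2HPO4-buffered CH2Cl2 at 0 °C is guided by hydrogen bonding to that hydroxyl. It passes through the racemic monoepoxy dienol F8 to the all-cis diepoxy alcohol F9.
   - Dess–Martin periodinane then oxidises C1, and the route is rejoined at 5.

3. Step 15.
   - What may go wrong: conjugate reduction of the enone or reductive opening of the epoxy ketone by the tin hydride, tin delivery to the internal alkyne carbon, or protodestannylation on silica.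
   - Fallback: no tin on the core; the chain is joined first and the alkyne is then reduced to the trans alkene.
   - Setting out from 23, Sonogashira coupling with 32 (PdCl2(PPh3)2, CuI, Et3N, THF/DMF, rt) gives the dienyne F10.
   - Trans-hydrosilylation with (EtO)3SiH and [Cp*Ru(MeCN)3]PF6 in CH2Cl2 at 0 °C gives the vinylsilane F11, with silicon on the carbon remote from the carbinol.
   - Protodesilylation with AgF in aqueous THF/MeOH replaces silicon by hydrogen with retention. This delivers the E alkene, and the route is rejoined at 33, so steps 15 and 22 are not needed.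

**Further compounds**
F1 | step 4 | racemic trans-2-azido-5,6-epoxy-3-hydroxy-4-(triethylsilyloxy)-4-[(trimethylsilyl)ethynyl]cyclohexan-1-one (one enantiomer drawn) | [N-]=[N+]=N[C@H]1[C@H](O)[C@](O[Si](CC)(CC)CC)(C#C[Si](C)(C)C)[C@@H]2O[C@@H]2C1=O
F2 | step 4 | racemic C3 methanesulfonate of F1 (one enantiomer drawn) | [N-]=[N+]=N[C@H]1[C@H](OS(C)(=O)=O)[C@](O[Si](CC)(CC)CC)(C#C[Si](C)(C)C)[C@@H]2O[C@@H]2C1=O
F3 | step 4 | mirror image of azido enone 7, (4R,5S,6R) | [N-]=[N+]=NC1=C[C@@](O[Si](CC)(CC)CC)(C#C[Si](C)(C)C)[C@H]2O[C@H]2C1=O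
F4 | step 4 | mirror image of iminophosphorane 19 | c1ccccc1P(c1ccccc1)(c1ccccc1)=NC1=C[C@@](O[Si](CC)(CC)CC)(C#C[Si](C)(C)C)[C@H]2O[C@H]2C1=O
F5 | step 4 | mirror image of amine 20 | NC1=C[C@@](O[Si](CC)(CC)CC)(C#C[Si](C)(C)C)[C@H]2O[C@H]2C1=O
F6 | step 4 | diastereomer of 21 with the (4R,5S,6R) core and the (R) chain | CCCC[C@@H](C)/C=C(\C)C(=O)NC1=C[C@@](O[Si](CC)(CC)CC)(C#C[Si](C)(C)C)[C@H]2O[C@H]2C1=O
F7 | step 3 | 4-(triethylsilyloxy)-4-[(trimethylsilyl)ethynyl]cyclohexa-2,5-dien-1-ol, C1–OH trans to OSiEt3 | O[C@@H]1C=C[C@](O[Si](CC)(CC)CC)(C#C[Si](C)(C)C)C=C1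
F8 | step 3 | racemic 5,6-epoxy-4-(triethylsilyloxy)-4-[(trimethylsilyl)ethynyl]cyclohex-2-en-1-ol, oxirane cis to C1–OH (one enantiomer drawn) | O[C@@H]1C=C[C@](O[Si](CC)(CC)CC)(C#C[Si](C)(C)C)[C@@H]2O[C@H]12
F9 | step 3 | 2,3:5,6-diepoxy-4-(triethylsilyloxy)-4-[(trimethylsilyl)ethynyl]cyclohexan-1-ol, C1–OH and both oxiranes cis, all trans to OSiEt3 | O[C@@H]1[C@@H]2O[C@@H]2[C@](O[Si](CC)(CC)CC)(C#C[Si](C)(C)C)[C@@H]3O[C@H]13
F10 | step 15 | 7,8-didehydro analogue of the target (dienyne) | CCCC[C@@H](C)/C=C(\C)C(=O)NC1=C[C@](O)(C#C/C=C/C=C/C(=O)NC2=C(O)CCC2=O)[C@@H]2O[C@@H]2C1=O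
F11 | step 15 | 8-(triethoxysilyl) derivative of the target, ring carbon C4 and dienyl chain trans across C7=C8 | CCCC[C@@H](C)/C=C(\C)C(=O)NC1=C[C@](O)(/C=C(/C=C/C=C/C(=O)NC2=C(O)CCC2=O)[Si](OCC)(OCC)OCC)[C@@H]2O[C@@H]2C1=O
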